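Numbering: C1 = ester C=O, C2 = CH(CH3), C3–C6 = ring carbons (C3–O2, C6–O1), C7–C8 = CH2CH2, C9 = ketone, C10 = C(=CH2).

**Plan**
1. Cuts, in order: C9–C10 (alkenyllithium + aldehyde), ring bond C5–C6, both C6–O bonds (ynone ketal + hydroperoxy alcohol), C3–O2 (H2O2 opening of an oxetane), C2–C3 (aldol).
2. Enabling feature: C6 is the O-bearing quaternary carbon next to the O1–O2 bond of the 1,2-dioxane, i.e. a ketone at the peroxyketal level, and C5 is a ring CH2 next to another CH2 (C4). C4=C5 can therefore enter as a (Z)-vinylsilane that a peroxycarbenium ion at C6 captures 6-endo.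
3. Forward: aldol → (Z)-vinylsilane diol → oxetane → 3-hydroperoxy alcohol → temporary 1,2,4-trioxepane → Lewis-acid opening and C5–C6 closure of the only ring → diimide → C1 oxidation/esterification → side chain joined at C9 last.
4. Helpers: SiMe3 and the trioxepane ring are lost in the key step; the C7≡C8 alkyne (slim sp group on C6) and the ring C4=C5 alkene are removed by diimide; C1 travels as CH2OH.
5. Stereochemistry: C2 and C3 from the auxiliary-controlled syn-aldol (C3 then inverted once in the oxetane opening); C6 relayed from C3 in the key step.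

Key step: step 10

Assumption: compounds 1, 2, 10, 12, 26 and 28 are bought; hydroperoxide 9 and ethereal H2O2 are handled cold, on small scale and without concentration to dryness.

**Step 1**
Reactants: 1 (S)-4-benzyl-3-propionyloxazolidin-2-one; 2 3-(trimethylsilyl)prop-2-ynal
Product: 4 (S)-4-benzyl-3-[(2S,3S)-3-hydroxy-2-methyl-5-(trimethylsilyl)pent-4-ynoyl]oxazolidin-2-one, via boron enolate 3 (not isolated)
Conditions: Bu2BOTf, i-Pr2NEt, CH2Cl2, 0 °C; 2, −78 → 0 °C; pH 7 buffer, MeOH, 30% H2O2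
Reagents that add atoms: none
Why: Evans boron syn-aldol; the (Z)-enolate 3 reacts through a Zimmerman–Traxler chair on the face away from the benzyl group, which sets C2 and C3 (2,3-syn).

**Step 2**
Reactants: 4
Product: 5 (S)-4-benzyl-3-[(2S,3S,4Z)-3-hydroxy-2-methyl-5-(trimethylsilyl)pent-4-enoyl]oxazolidin-2-one
Conditions: H2 (1 atm), Lindlar catalyst, quinoline, EtOAc, rt
Reagents that add atoms: none
Why: Lindlar semihydrogenation adds H2 syn to the silylalkyne and should stop at the (Z)-vinylsilane.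

**Step 3**
Reactants: 5
Product: 6 (2R,3S,4Z)-2-methyl-5-(trimethylsilyl)pent-4-ene-1,3-diol
Conditions: LiBH4, MeOH (2 equiv), THF, 0 °C
Reagents that add atoms: none
Why: Reductive cleavage of the N-acyl oxazolidinone gives the primary alcohol without touching C2 or C3.

**Step 4**
Reactants: 6
Product: 8 (2S,3R)-3-methyl-2-[(Z)-2-(trimethylsilyl)ethenyl]oxetane, via primary tosylate 7 (not isolated)
Conditions: n-BuLi (1 equiv), THF, 0 °C; TsCl (1 equiv); n-BuLi (1 equiv), 0 → 50 °C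
Reagents that add atoms: none
Why: Selective primary tosylation and intramolecular Williamson etherification (4-exo-tet) give the oxetane with retention at C3, because the C3–O bond is not broken.

**Step 5**
Reactants: 8
Product: 9 (2R,3R,4Z)-3-hydroperoxy-2-methyl-5-(trimethylsilyl)pent-4-en-1-ol
Conditions: anhydrous H2O2 in Et2O (excess), Yb(OTf)3 (cat.), Et2O, 0 °C
Reagents that add atoms: hydrogen peroxide, OO
Why: Lewis-acid-catalysed opening of an oxetane by H2O2 (known route to 3-hydroperoxy alkanols) should occur at the allylic carbon with inversion, turning the 2,3-syn alcohol into the 2,3-anti hydroperoxide needed at C3.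

**Step 6**
Reactants: 10 prop-2-yn-1-ol
Product: 11 tert-butyldiphenyl(prop-2-yn-1-yloxy)silane
Conditions: TBDPSCl, imidazole, CH2Cl2, 0 °C → rt
Reagents that add atoms: tert-butyl(chloro)diphenylsilane, CC(C)(C)[Si](Cl)(c1ccccc1)c1ccccc1
Why: Standard silylation; TBDPS is chosen to survive the later acid and Lewis-acid steps.

**Step 7**
Reactants: 11; 12 N-methoxy-N-methylacetamide
Product: 14 5-[(tert-butyldiphenylsilyl)oxy]pent-3-yn-2-one, via lithium acetylide 13 (not isolated)
Conditions: n-BuLi, THF, −78 °C; 12, −78 → 0 °C; aq. NH4Cl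
Reagents that add atoms: none
Why: Weinreb ketone synthesis; the chelated tetrahedral intermediate prevents over-addition.

**Step 8**
Reactants: 14
Product: 15 tert-butyl[(4,4-dimethoxypent-2-yn-1-yl)oxy]diphenylsilane
Conditions: HC(OMe)3, MeOH, TsOH·H2O (cat.), rt
Reagents that add atoms: trimethyl orthoformate, COC(OC)OC
Why: Acid-catalysed ketalisation with orthoformate as water scavenger converts the ynone into a ketal that can exchange with the hydroperoxide.

**Step 9**
Reactants: 9; 15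
Product: 16 (6R,7R)-3-{3-[(tert-butyldiphenylsilyl)oxy]prop-1-yn-1-yl}-3,6-dimethyl-7-[(Z)-2-(trimethylsilyl)ethenyl]-1,2,4-trioxepane (both C3 epimers)
Conditions: CSA (cat.), 4 Å MS, CH2Cl2, 0 °C → rt
Reagents that add atoms: none
Why: Acid-catalysed transketalisation of a 3-hydroperoxy alkanol with a ketal gives the seven-membered cyclic peroxyketal (known condensation type); the ketal-carbon epimers converge in step 10.

**Step 10**
Reactants: 16
Product: 20 (2R)-2-[(3S,6R)-6-{3-[(tert-butyldiphenylsilyl)oxy]prop-1-yn-1-yl}-6-methyl-3,6-dihydro-1,2-dioxin-3-yl]propan-1-ol, via peroxycarbenium triflate 17 (not isolated), via beta-silyl cation 18 (not isolated), via TMS ether 19 (not isolated)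
Conditions: TMSOTf (1 equiv), 2,6-di-tert-butyl-4-methylpyridine, CH2Cl2, −78 → −40 °C; aq. NaHCO3; citric acid, MeOH, 0 °C
Reagents that add atoms: none
Why: Proposed new method: TMSOTf silylates the more basic ether oxygen of the trioxepane, the C6–O(alkyl) bond ionises to the alkynyl peroxycarbenium ion 17, the silicon-bearing carbon C5 of the (Z)-vinylsilane attacks C6, and the β-silyl cation 18 loses Me3Si+ (regenerating TMSOTf) to leave the ring C4=C5 alkene. The closest known reaction types are the Lewis-acid-mediated intramolecular capture of peroxycarbenium ions from monoperoxyketals by allylsilanes and alkenes, and the (Z)-vinylsilane-terminated cyclisation of acetal-derived oxocarbenium ions to 5,6-dihydro-2H-pyrans. The one ring formed, the 3,6-dihydro-1,2-dioxine, closes 6-endo-trig with respect to the vinylsilane through a chair-like transition state in which the C–Si bond is pseudo-axial for σ–p overlap. C6 is set by C3: the C3 side chain must be pseudo-equatorial to avoid a 1,3-diaxial clash with the pseudo-axial SiMe3 on C5, and the peroxycarbenium ion should react in the geometry with O2 syn to the slim sp-hybridised alkynyl group, which places the alkyne axial (cis to the C3 side chain) and the methyl equatorial. The step needs C–O(alkyl) rather than C–OO ionisation (ether oxygen is the better Lewis base), attack at C6 rather than the alkyne terminus (six- versus eight-membered ring), ipso attack (β-silicon effect) and C6 facial control (alkyne/methyl size difference plus the silyl-locked chair).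

**Step 11**
Reactants: 20
Product: 21 (2R)-2-[(3S,6S)-6-{3-[(tert-butyldiphenylsilyl)oxy]propyl}-6-methyl-1,2-dioxan-3-yl]propan-1-ol
Conditions: KO2CN=NCO2K (large excess, portions), AcOH, MeOH/CH2Cl2, 0 °C → rt
Reagents that add atoms: none
Why: Diimide transfers H2 concertedly to the ring alkene and twice to the alkyne without reducing the O–O bond, the standard way to saturate 3,6-dihydro-1,2-dioxines.

**Step 12**
Reactants: 21
Product: 22 (2S)-2-[(3S,6S)-6-{3-[(tert-butyldiphenylsilyl)oxy]propyl}-6-methyl-1,2-dioxan-3-yl]propanoic acid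
Conditions: TEMPO (cat.), PhI(OAc)2, MeCN/pH 7 buffer, rt
Reagents that add atoms: water, O
Why: TEMPO/PhI(OAc)2 oxidises the primary alcohol through the aldehyde hydrate to the acid under near-neutral conditions that spare the peroxide, the silyl ether and the C2 centre.

**Step 13**
Reactants: 22
Product: 23 methyl (2S)-2-[(3S,6S)-6-{3-[(tert-butyldiphenylsilyl)oxy]propyl}-6-methyl-1,2-dioxan-3-yl]propanoate
Conditions: TMSCHN2, MeOH/toluene, 0 °C
Reagents that add atoms: (trimethylsilyl)diazomethane, C[Si](C)(C)C=[N+]=[N-]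
Why: Non-basic esterification with a diazoalkane leaves the base-sensitive β-peroxy ester intact.

**Step 14**
Reactants: 23
Product: 24 methyl (2S)-2-[(3S,6S)-6-(3-hydroxypropyl)-6-methyl-1,2-dioxan-3-yl]propanoate
Conditions: TBAF, AcOH (1:1), THF, rt
Reagents that add atoms: none
Why: Acetic-acid-buffered fluoride removes the TBDPS group without base-induced β-elimination of the peroxide.

**Step 15**
Reactants: 24
Product: 25 methyl (2S)-2-[(3S,6R)-6-methyl-6-(3-oxopropyl)-1,2-dioxan-3-yl]propanoate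
Conditions: Dess–Martin periodinane, NaHCO3, CH2Cl2, 0 °C → rt
Reagents that add atoms: none
Why: Dess–Martin oxidation gives the C9 aldehyde under neutral, peroxide-compatible conditions.

**Step 16**
Reactants: 26 4-bromo-2-methylbutan-2-ol
Product: 27 [(4-bromo-2-methylbutan-2-yl)oxy]trimethylsilane
Conditions: TMSCl, imidazole, CH2Cl2, 0 °C → rt
Reagents that add atoms: chlorotrimethylsilane, C[Si](C)(C)Cl
Why: Silylation masks the tertiary alcohol for the two organometallic steps with a group that falls off in mild acid.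

**Step 17**
Reactants: 27; 28 2,3-dibromopropene
Product: 30 [(6-bromo-2-methylhept-6-en-2-yl)oxy]trimethylsilane, via Grignard reagent 29 (not isolated)
Conditions: Mg, THF; CuI (cat.), 28, THF, 0 °C
Reagents that add atoms: none
Why: Copper-catalysed coupling of a Grignard reagent with 2,3-dibromopropene at the allylic bromide is an established route to 2-bromo-1-alkenes.

**Step 18**
Reactants: 30; 25
Product: 33 methyl (2S)-2-[(3S,6S)-6-(3,7-dihydroxy-7-methyl-4-methylideneoctyl)-6-methyl-1,2-dioxan-3-yl]propanoate (both carbinol epimers), via alkenyllithium 31 (not isolated), via TMS ether adduct 32 (not isolated)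
Conditions: 30, t-BuLi (2 equiv), Et2O, −78 °C; 25, −78 °C; AcOH; citric acid, MeOH, rt
Reagents that add atoms: none
Why: Br–Li exchange and 1,2-addition to the aldehyde, which at −78 °C should outpace attack on the ester or the hindered dialkyl peroxide; the new carbinol centre is unselective but is oxidised in step 19, and the TMS ether is cleaved in acidic methanol.

**Step 19**
Reactants: 33
Product: 34 aikupikoxide D, methyl (2S)-2-[(3S,6R)-6-(7-hydroxy-7-methyl-4-methylidene-3-oxooctyl)-6-methyl-1,2-dioxan-3-yl]propanoate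
Conditions: Dess–Martin periodinane, NaHCO3, CH2Cl2, 0 °C
Reagents that add atoms: none
Why: Dess–Martin oxidation converts the secondary allylic alcohol into the enone while the tertiary alcohol cannot react.

**Compound list**
1 | (S)-4-benzyl-3-propionyloxazolidin-2-one | CCC(=O)N1[C@@H](Cc2ccccc2)COC1=O | starting material
2 | 3-(trimethylsilyl)prop-2-ynal | C[Si](C)(C)C#CC=O | starting material
3 | dibutylboron (Z)-enolate of 1 | C/C=C(\OB(CCCC)CCCC)N1[C@@H](Cc2ccccc2)COC1=O | intermediate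
4 | (S)-4-benzyl-3-[(2S,3S)-3-hydroxy-2-methyl-5-(trimethylsilyl)pent-4-ynoyl]oxazolidin-2-one | C[Si](C)(C)C#C[C@H]([C@H](C)C(=O)N1[C@@H](Cc2ccccc2)COC1=O)O | intermediate
5 | (S)-4-benzyl-3-[(2S,3S,4Z)-3-hydroxy-2-methyl-5-(trimethylsilyl)pent-4-enoyl]oxazolidin-2-one | C[Si](C)(C)/C=C\[C@H]([C@H](C)C(=O)N1[C@@H](Cc2ccccc2)COC1=O)O | intermediate
6 | (2R,3S,4Z)-2-methyl-5-(trimethylsilyl)pent-4-ene-1,3-diol | C[Si](C)(C)/C=C\[C@H]([C@H](C)CO)O | intermediate
7 | (2R,3S,4Z)-3-hydroxy-2-methyl-5-(trimethylsilyl)pent-4-en-1-yl 4-methylbenzenesulfonate | C[Si](C)(C)/C=C\[C@H]([C@H](C)COS(=O)(=O)c1ccc(C)cc1)O | intermediate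
8 | (2S,3R)-3-methyl-2-[(Z)-2-(trimethylsilyl)ethenyl]oxetane | C[Si](C)(C)/C=C\[C@H]([C@H](C)C1)O1 | intermediate
9 | (2R,3R,4Z)-3-hydroperoxy-2-methyl-5-(trimethylsilyl)pent-4-en-1-ol | C[Si](C)(C)/C=C\[C@@H]([C@H](C)CO)OO | intermediate
10 | prop-2-yn-1-ol | C#CCO | starting material
11 | tert-butyldiphenyl(prop-2-yn-1-yloxy)silane | C#CCO[Si](c1ccccc1)(c1ccccc1)C(C)(C)C | intermediate
12 | N-methoxy-N-methylacetamide | CC(=O)N(C)OC | starting material
13 | lithium acetylide of 11 | [Li]C#CCO[Si](c1ccccc1)(c1ccccc1)C(C)(C)C | intermediate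
14 | 5-[(tert-butyldiphenylsilyl)oxy]pent-3-yn-2-one | CC(=O)C#CCO[Si](c1ccccc1)(c1ccccc1)C(C)(C)C | intermediate
15 | tert-butyl[(4,4-dimethoxypent-2-yn-1-yl)oxy]diphenylsilane | COC(C)(OC)C#CCO[Si](c1ccccc1)(c1ccccc1)C(C)(C)C | intermediate
16 | (6R,7R)-3-{3-[(tert-butyldiphenylsilyl)oxy]prop-1-yn-1-yl}-3,6-dimethyl-7-[(Z)-2-(trimethylsilyl)ethenyl]-1,2,4-trioxepane, both C3 epimers | C[Si](C)(C)/C=C\[C@@H]([C@H](C)CO1)OOC1(C)C#CCO[Si](c2ccccc2)(c3ccccc3)C(C)(C)C | intermediate
17 | ring-opened peroxycarbenium triflate (C1–OSiMe3, O2–O1+=C6) | C[Si](C)(C)/C=C\[C@@H]([C@H](C)CO[Si](C)(C)C)O[O+]=C(C)C#CCO[Si](c1ccccc1)(c2ccccc2)C(C)(C)C.[O-]S(=O)(=O)C(F)(F)F | intermediate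
18 | cyclised β-silyl cation (C5–SiMe3 pseudo-axial, cation at C4), triflate | CC(C)(C)[Si](c2ccccc2)(c3ccccc3)OCC#C[C@@]1(C)C([Si](C)(C)C)[CH+][C@@H]([C@H](C)CO[Si](C)(C)C)OO1.[O-]S(=O)(=O)C(F)(F)F | intermediate
19 | trimethylsilyl ether of 20 | CC(C)(C)[Si](c2ccccc2)(c3ccccc3)OCC#C[C@@]1(C)C=C[C@@H]([C@H](C)CO[Si](C)(C)C)OO1 | intermediate
20 | (2R)-2-[(3S,6R)-6-{3-[(tert-butyldiphenylsilyl)oxy]prop-1-yn-1-yl}-6-methyl-3,6-dihydro-1,2-dioxin-3-yl]propan-1-ol | CC(C)(C)[Si](c2ccccc2)(c3ccccc3)OCC#C[C@@]1(C)C=C[C@@H]([C@H](C)CO)OO1 | intermediate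
21 | (2R)-2-[(3S,6S)-6-{3-[(tert-butyldiphenylsilyl)oxy]propyl}-6-methyl-1,2-dioxan-3-yl]propan-1-ol | CC(C)(C)[Si](c2ccccc2)(c3ccccc3)OCCC[C@@]1(C)CC[C@@H]([C@H](C)CO)OO1 | intermediate
22 | (2S)-2-[(3S,6S)-6-{3-[(tert-butyldiphenylsilyl)oxy]propyl}-6-methyl-1,2-dioxan-3-yl]propanoic acid | CC(C)(C)[Si](c2ccccc2)(c3ccccc3)OCCC[C@@]1(C)CC[C@@H]([C@H](C)C(=O)O)OO1 | intermediate
23 | methyl (2S)-2-[(3S,6S)-6-{3-[(tert-butyldiphenylsilyl)oxy]propyl}-6-methyl-1,2-dioxan-3-yl]propanoate | CC(C)(C)[Si](c2ccccc2)(c3ccccc3)OCCC[C@@]1(C)CC[C@@H]([C@H](C)C(=O)OC)OO1 | intermediate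
24 | methyl (2S)-2-[(3S,6S)-6-(3-hydroxypropyl)-6-methyl-1,2-dioxan-3-yl]propanoate | OCCC[C@@]1(C)CC[C@@H]([C@H](C)C(=O)OC)OO1 | intermediate
25 | methyl (2S)-2-[(3S,6R)-6-methyl-6-(3-oxopropyl)-1,2-dioxan-3-yl]propanoate | O=CCC[C@@]1(C)CC[C@@H]([C@H](C)C(=O)OC)OO1 | intermediate
26 | 4-bromo-2-methylbutan-2-ol | CC(C)(O)CCBr | starting material
27 | [(4-bromo-2-methylbutan-2-yl)oxy]trimethylsilane | CC(C)(CCBr)O[Si](C)(C)C | intermediate
28 | 2,3-dibromopropene | C=C(Br)CBr | starting material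
29 | {3-methyl-3-[(trimethylsilyl)oxy]butyl}magnesium bromide | CC(C)(CC[Mg]Br)O[Si](C)(C)C | intermediate
30 | [(6-bromo-2-methylhept-6-en-2-yl)oxy]trimethylsilane | C=C(Br)CCCC(C)(C)O[Si](C)(C)C | intermediate
31 | {6-methyl-6-[(trimethylsilyl)oxy]hept-1-en-2-yl}lithium | [Li]C(=C)CCCC(C)(C)O[Si](C)(C)C | intermediate
32 | methyl (2S)-2-[(3S,6S)-6-{3-hydroxy-7-methyl-4-methylidene-7-[(trimethylsilyl)oxy]octyl}-6-methyl-1,2-dioxan-3-yl]propanoate, both carbinol epimers | C=C(CCCC(C)(C)O[Si](C)(C)C)C(O)CC[C@@]1(C)CC[C@@H]([C@H](C)C(=O)OC)OO1 | intermediate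
33 | methyl (2S)-2-[(3S,6S)-6-(3,7-dihydroxy-7-methyl-4-methylideneoctyl)-6-methyl-1,2-dioxan-3-yl]propanoate, both carbinol epimers | C=C(CCCC(C)(C)O)C(O)CC[C@@]1(C)CC[C@@H]([C@H](C)C(=O)OC)OO1 | intermediate
34 | aikupikoxide D | C=C(CCCC(C)(C)O)C(=O)CC[C@@]1(C)CC[C@@H]([C@H](C)C(=O)OC)OO1 | target

**Step count**
Total: 19 steps. Longest linear sequence: 14 steps (1–5, 9–15, 18, 19).

**Steps most likely to fail**

Step 10. What may go wrong: ionisation at the peroxy C–O bond or O–O heterolysis instead of peroxycarbenium formation, protodesilylation of the vinylsilane before C–C bond formation, or poor facial control at C6. Fallback (known chemistry; sets out from 14 and 1, returns at 21): the ring is closed at O2–C3 instead. Ynone 14 is hydrogenated (H2, Pd/C) to 5-[(tert-butyldiphenylsilyl)oxy]pentan-2-one F1. Wittig reaction with the ylide from commercial [2-(1,3-dioxolan-2-yl)ethyl]triphenylphosphonium bromide (KHMDS, THF) gives tert-butyl{[6-(1,3-dioxolan-2-yl)-4-methylhex-4-en-1-yl]oxy}diphenylsilane F2 (E/Z mixture), and mild aqueous acid releases 7-[(tert-butyldiphenylsilyl)oxy]-4-methylhept-3-enal F3. Evans syn-aldol of F3 with 1 (as in step 1, through enolate 3) gives (S)-4-benzyl-3-[(2S,3R)-9-[(tert-butyldiphenylsilyl)oxy]-3-hydroxy-2,6-dimethylnon-5-enoyl]oxazolidin-2-one F4. LiBH4 gives (2R,3R)-9-[(tert-butyldiphenylsilyl)oxy]-2,6-dimethylnon-5-ene-1,3-diol F5, which is converted as in step 4 through the primary tosylate F6 into tert-butyl({4-methyl-6-[(2R,3R)-3-methyloxetan-2-yl]hex-4-en-1-yl}oxy)diphenylsilane F7. Isayama–Mukaiyama hydroperoxysilylation (Co(acac)2, Et3SiH, O2) places a tertiary silylperoxy group at C6 to give tert-butyl({4-methyl-6-[(2R,3R)-3-methyloxetan-2-yl]-4-[(triethylsilyl)peroxy]hexyl}oxy)diphenylsilane F8 as both C6 epimers. TMSOTf-promoted 6-exo opening of the oxetane by the peroxide oxygen, with inversion at C3, should give 21 and its C6 epimer, which are separated by chromatography.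

Step 5. What may go wrong: ionisation of the allylic C–O bond to an allyl cation with loss of stereospecificity at C3, SN2′ attack, or acid-induced protodesilylation. Fallback (sets out from 6, returns at 9): intermolecular sulfonate displacement. Diol 6 is silylated at the primary hydroxyl (TBSCl, imidazole) to (2R,3S,4Z)-1-[(tert-butyldimethylsilyl)oxy]-2-methyl-5-(trimethylsilyl)pent-4-en-3-ol F9. Mesylation (MsCl, Et3N, −20 °C) gives (2R,3S,4Z)-1-[(tert-butyldimethylsilyl)oxy]-2-methyl-5-(trimethylsilyl)pent-4-en-3-yl methanesulfonate F10. Displacement with 2-methoxyprop-2-yl hydroperoxide (CsOH, DMF, 0 °C) should proceed with inversion to tert-butyl{[(2R,3R,4Z)-3-[(2-methoxypropan-2-yl)peroxy]-2-methyl-5-(trimethylsilyl)pent-4-en-1-yl]oxy}dimethylsilane F11. AcOH/THF/H2O then removes the perketal and the TBS group to give 9.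

Step 18. What may go wrong: attack of the organolithium on the O–O bond, or deprotonation α to the ester followed by β-elimination of the peroxide. Fallback (sets out from 25 and 30, returns at 34): neutral acyl cross-coupling in place of carbonyl addition. Pinnick oxidation of 25 (NaClO2, NaH2PO4, 2-methylbut-2-ene) gives 3-[(3R,6S)-6-[(2S)-1-methoxy-1-oxopropan-2-yl]-3-methyl-1,2-dioxan-3-yl]propanoic acid F12, and (COCl)2 with catalytic DMF gives its acid chloride F13. Bromide 30 is converted (t-BuLi, then Bu3SnCl) into tributyl{6-methyl-6-[(trimethylsilyl)oxy]hept-1-en-2-yl}stannane F14. Stille acylation of F13 with F14 (Pd2(dba)3, tri(2-furyl)phosphine, toluene) should give the trimethylsilyl ether of aikupikoxide D F15, and citric acid in MeOH gives 34.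

**Further compounds**
F1 | step 10 | 5-[(tert-butyldiphenylsilyl)oxy]pentan-2-one | CC(=O)CCCO[Si](c1ccccc1)(c1ccccc1)C(C)(C)C
F2 | step 10 | tert-butyl{[6-(1,3-dioxolan-2-yl)-4-methylhex-4-en-1-yl]oxy}diphenylsilane (E/Z) | CC(=CCC1OCCO1)CCCO[Si](c2ccccc2)(c3ccccc3)C(C)(C)C
F3 | step 10 | 7-[(tert-butyldiphenylsilyl)oxy]-4-methylhept-3-enal | CC(=CCC=O)CCCO[Si](c1ccccc1)(c2ccccc2)C(C)(C)C
F4 | step 10 | (S)-4-benzyl-3-[(2S,3R)-9-[(tert-butyldiphenylsilyl)oxy]-3-hydroxy-2,6-dimethylnon-5-enoyl]oxazolidin-2-one | CC(=CC[C@H]([C@H](C)C(=O)N1[C@@H](Cc2ccccc2)COC1=O)O)CCCO[Si](c3ccccc3)(c4ccccc4)C(C)(C)C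
F5 | step 10 | (2R,3R)-9-[(tert-butyldiphenylsilyl)oxy]-2,6-dimethylnon-5-ene-1,3-diol | CC(=CC[C@H]([C@H](C)CO)O)CCCO[Si](c1ccccc1)(c2ccccc2)C(C)(C)C
F6 | step 10 | (2R,3R)-9-[(tert-butyldiphenylsilyl)oxy]-3-hydroxy-2,6-dimethylnon-5-en-1-yl 4-methylbenzenesulfonate | CC(=CC[C@H]([C@H](C)COS(=O)(=O)c1ccc(C)cc1)O)CCCO[Si](c2ccccc2)(c3ccccc3)C(C)(C)C
F7 | step 10 | tert-butyl({4-methyl-6-[(2R,3R)-3-methyloxetan-2-yl]hex-4-en-1-yl}oxy)diphenylsilane | CC(=CC[C@H]([C@H](C)C1)O1)CCCO[Si](c2ccccc2)(c3ccccc3)C(C)(C)C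
F8 | step 10 | tert-butyl({4-methyl-6-[(2R,3R)-3-methyloxetan-2-yl]-4-[(triethylsilyl)peroxy]hexyl}oxy)diphenylsilane, both C4 epimers | CC(CC[C@H]([C@H](C)C1)O1)(OO[Si](CC)(CC)CC)CCCO[Si](c2ccccc2)(c3ccccc3)C(C)(C)C
F9 | step 5 | (2R,3S,4Z)-1-[(tert-butyldimethylsilyl)oxy]-2-methyl-5-(trimethylsilyl)pent-4-en-3-ol | C[Si](C)(C)/C=C\[C@H]([C@H](C)CO[Si](C)(C)C(C)(C)C)O
F10 | step 5 | (2R,3S,4Z)-1-[(tert-butyldimethylsilyl)oxy]-2-methyl-5-(trimethylsilyl)pent-4-en-3-yl methanesulfonate | C[Si](C)(C)/C=C\[C@H]([C@H](C)CO[Si](C)(C)C(C)(C)C)OS(C)(=O)=O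
F11 | step 5 | tert-butyl{[(2R,3R,4Z)-3-[(2-methoxypropan-2-yl)peroxy]-2-methyl-5-(trimethylsilyl)pent-4-en-1-yl]oxy}dimethylsilane | C[Si](C)(C)/C=C\[C@@H]([C@H](C)CO[Si](C)(C)C(C)(C)C)OOC(C)(C)OC
F12 | step 18 | 3-[(3R,6S)-6-[(2S)-1-methoxy-1-oxopropan-2-yl]-3-methyl-1,2-dioxan-3-yl]propanoic acid | OC(=O)CC[C@@]1(C)CC[C@@H]([C@H](C)C(=O)OC)OO1
F13 | step 18 | 3-[(3R,6S)-6-[(2S)-1-methoxy-1-oxopropan-2-yl]-3-methyl-1,2-dioxan-3-yl]propanoyl chloride | ClC(=O)CC[C@@]1(C)CC[C@@H]([C@H](C)C(=O)OC)OO1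
F14 | step 18 | tributyl{6-methyl-6-[(trimethylsilyl)oxy]hept-1-en-2-yl}stannane | C=C(CCCC(C)(C)O[Si](C)(C)C)[Sn](CCCC)(CCCC)CCCC
F15 | step 18 | trimethylsilyl ether of aikupikoxide D | C=C(CCCC(C)(C)O[Si](C)(C)C)C(=O)CC[C@@]1(C)CC[C@@H]([C@H](C)C(=O)OC)OO1
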